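## The problem

The target 24 is a flavonol (2-aryl-3-hydroxy-4H-chromen-4-one) whose ring A has no C–H bond left. C5 and C7 carry hydroxyl groups, C6 and C8 carry methoxyl groups, and C8a carries the ring oxygen, so five neighbouring C–O bonds must be placed on one benzene ring. The two methyl ethers have to stay distinct from the two phenols from the first step to the last. Ring C is fused to ring A across C4a–C8a and bears the catechol ring B at C2, a hydroxyl at C3 and the carbonyl at C4. The target has no stereocentre, so the task is one of regiochemistry and of telling oxygens apart; stereocentres that arise on the way are racemic and are erased. The free polyphenol is oxidised readily in basic, aerobic media and its pyranone is opened by hot hydroxide or alkoxide, so the phenols should be unveiled last and under neutral conditions. The feature that makes the key step possible is that C3 is a single carbon between C2 and C4. Without it, ring C is the furan ring of a 2-aryl-3-oxybenzofuran, and the pyranone is that furan with one carbon inserted into its C2=C3 enol ether bond.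

## Retrosynthesis

**O–benzyl bonds.** The four O–CH2Ph bonds of the tetrabenzyl ether 23 are cut last, leading back from 24. Benzyl is preferred to methyl, which could not be told from the C6 and C8 methoxyls, and to silyl or acetal groups, which would not outlast the bases and acids used earlier. The forward step asks only that the C2=C3 bond of a flavonol survive hydrogenolysis.

**C3–O bond.** 23 is traced to the 3-bromide 21 through the pinacol boronate 22. The detour through boron is chosen over direct displacement by an oxygen nucleophile, because such nucleophiles add to C2 of 3-halochromones and open or contract ring C. The forward step asks for oxidative addition into a hindered but electron-poor vinylic C–Br bond and an oxidation that the benzyl ethers tolerate.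

**C2–C3 and C3–C4 bonds (key cut).** Both bonds to C3 are cut together, and C3 leaves as the carbon of bromoform 18; what remains is the 3-siloxybenzofuran 17. The neighbouring cuts at O1–C2 or C4–C4a lead to open-chain diketone or chalcone logic and leave C3 unfunctionalised. This cut shrinks ring C to a furan and delivers C3 already bearing a handle. The forward reaction must pick the enol ether double bond over every arene, pass through the cyclopropane 19 and the flavylium salt 20, and shed the silyl group.

**O–Si and C3a–C3 bonds.** 17 is the enol silyl ether of benzofuranone 16, and 16 is opened at the aryl–carbonyl bond to the acid 14, which closes by way of the mixed anhydride 15. Closing this bond last uses the only free position of ring A, which lies between two oxygen substituents, so regiochemistry is not in question. The forward Friedel–Crafts closure must be mild enough for four benzyl ethers.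

**Aryl ether C–O bond.** 14 comes from ester 13, which is cut at the ether oxygen into phenol 8 and the α-bromo ester 12. This joins the two halves in a simple substitution and leaves each half a monocyclic benzene. The forward step needs a phenol with exactly one free hydroxyl.

**Ring B fragment.** 12 is the α-bromination product of ester 10, reached by way of the silyl ketene acetal 11, and 10 is the perbenzylated form of 3,4-dihydroxyphenylacetic acid 9. One operation protects both phenols and the acid.

**Ring A fragment.** Phenol 8 is taken back through bromide 7 and bromophenol 6 to the symmetric dibromide 3, then to benzyl ether 2 and syringol 1. Both bromines are introduced while the molecule is still symmetric, so their positions are unambiguous. They are then converted one at a time, the first by way of the aryllithium 4 and the boronate 5, which avoids a statistical mono-alkylation of a resorcinol. 1 supplies the methoxy–oxygen–methoxy triad, and its own oxygen becomes the C7 hydroxyl.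

## Roads not taken

Alternative 1: The cut is at C4a–C4 and C4–C3. The aryl iodide 1,3,5-tris(benzyloxy)-2-iodo-4,6-dimethoxybenzene A2, carbon monoxide A4 and the alkyne 1,2-bis(benzyloxy)-4-ethynylbenzene A3 would be joined under PdCl2(PPh3)2 and CuI to the ynone 3-[3,4-bis(benzyloxy)phenyl]-1-[2,4,6-tris(benzyloxy)-3,5-dimethoxyphenyl]prop-2-yn-1-one A1.
- Merits: the plan is convergent, C4 comes from the cheapest one-carbon source, A2 is symmetric, and the reaction type is known.
- Weak points: the iodine of A2 sits between two benzyloxy groups on a very electron-rich ring. Oxidative addition is slow and the acyl-palladium stage is congested, so direct coupling of A2 with A3 without uptake of A4, and homocoupling of A3, compete. A1 is still open-chain. Ring C then needs removal of one of two equivalent ortho benzyl groups and a 6-endo closure that competes with 5-exo closure. C3 is still unoxidised and needs a late hydroxylation.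
- Comparison: every reaction type on this road is known, which the chosen plan cannot say of step 12. Against that, the chosen plan closes ring C and functionalises C3 in one operation, never has to desymmetrise ring A after the carbonyl is in place, and avoids a carbonylation at a doubly ortho-substituted carbon.

Alternative 2: The cut is at C6–O and C8–O. Quercetin A7 would be perbenzylated and brominated to the dibromide 3,5,7-tris(benzyloxy)-2-[3,4-bis(benzyloxy)phenyl]-6,8-dibromo-4H-chromen-4-one A6. Sodium methoxide A8 with CuBr would then replace both bromines to give 3,5,7-tris(benzyloxy)-2-[3,4-bis(benzyloxy)phenyl]-6,8-dimethoxy-4H-chromen-4-one A5, and hydrogenolysis of A5 would finish.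
- Merits: it is by far the shortest road. All fifteen skeletal carbons and five of the seven oxygen substituents are bought with A7, and the key step is a known Ullmann-type methoxylation.
- Weak points: benzylation of the chelated C5 hydroxyl of A7 is slow, and bromination must stop at C6 and C8 without touching ring B. Both bromines of A6 lie between two oxygen substituents, so copper insertion is hindered and hydrodebromination competes. Hot A8 can add to C2 and open the pyranone, and can attack benzyl ethers.
- Comparison: in length and in precedent this road is better than the chosen one, and if the target alone were wanted it would be tried first. The chosen plan sets against it that no finished flavonol core has to survive forcing nucleophilic conditions. Ring B comes from an arylacetic acid and C3 arrives as a bromide, so both can be varied. Each ring A oxygen is fixed before the chromone exists.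

Alternative 3: The cut is at C8–C8a, with C4a–C5 made one step earlier. The C5-metalated form of the pyranone 3-(benzyloxy)-2-[3,4-bis(benzyloxy)phenyl]-4H-pyran-4-one A12 would add to the squarate 3-(benzyloxy)-4-methoxycyclobut-3-ene-1,2-dione A11 to give the cyclobutenone 2-(benzyloxy)-4-[5-(benzyloxy)-6-[3,4-bis(benzyloxy)phenyl]-4-oxo-4H-pyran-3-yl]-4-hydroxy-3-methoxycyclobut-2-en-1-one A10. Heating A10 would open the four-membered ring to the dienylketene (3Z)-2-(benzyloxy)-4-[5-(benzyloxy)-6-[3,4-bis(benzyloxy)phenyl]-4-oxo-4H-pyran-3-yl]-4-hydroxy-3-methoxybuta-1,3-dien-1-one A13. A six-electron closure of A13 onto the pyranone C–H next to oxygen, followed by tautomerisation, would give the hydroquinone 3,7-bis(benzyloxy)-2-[3,4-bis(benzyloxy)phenyl]-5,8-dihydroxy-6-methoxy-4H-chromen-4-one A9.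
- Merits: ring A is built in one thermal step of a known type. In A9 the C8 hydroxyl is free while the C5 hydroxyl is hydrogen-bonded to the carbonyl, so the last methyl group could be placed selectively.
- Weak points: A12 is itself a multistep target and its most acidic C–H is the one next to the ring oxygen, not C5. A11 offers two nearly equal carbonyl groups, and addition to the wrong one leads to the 6-benzyloxy-7-methoxy series. The 5,8-hydroquinone A9 is easily oxidised, and one methylation still remains.
- Comparison: the key reaction type is known here and is not in the chosen plan, and both plans close a ring in the key step. The chosen plan reaches its key substrate in fewer operations, takes the ring A pattern unambiguously from syringol 1, and has no regiochemical branch point of the squarate kind.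

Key step: step 12

Remark on the chemistry: compounds 12 to 16 carry one stereocentre and are racemic by design, and it is erased when the enol ether 17 forms; the two stereocentres of 19 are likewise racemic and vanish on ring opening, and the target is achiral.

## Route

Step 1
Reactants: 1 2,6-dimethoxyphenol (syringol)
Product: 2 2-(benzyloxy)-1,3-dimethoxybenzene
Conditions: BnBr, K2CO3, DMF, 60 °C
Reagents that add atoms: benzyl bromide, BrCc1ccccc1
Why: Williamson ether synthesis; the phenoxide of 1 is alkylated by a reactive benzylic bromide, and this benzyl group marks the oxygen that ends as the free C7 hydroxyl.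

Step 2
Reactants: 2 2-(benzyloxy)-1,3-dimethoxybenzene
Product: 3 3-(benzyloxy)-1,5-dibromo-2,4-dimethoxybenzene
Conditions: NBS (2.1 equiv), MeCN, 0 °C → rt, dark
Reagents that add atoms: N-bromosuccinimide, O=C1CCC(=O)N1Br
Why: Electrophilic aromatic bromination; each bromine should enter ortho to one methoxyl and para to the other, the activated sites of a 1,2,3-trialkoxybenzene, while the position para to the twisted benzyloxy group is the least activated. Ionic conditions spare the benzylic CH2.

Step 3
Reactants: 3 3-(benzyloxy)-1,5-dibromo-2,4-dimethoxybenzene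
Product: 6 3-(benzyloxy)-5-bromo-2,4-dimethoxyphenol, via aryllithium 4 (not isolated), via dimethyl arylboronate 5 (not isolated)
Conditions: n-BuLi (1.05 equiv), THF, −78 °C; B(OMe)3, −78 → 0 °C; AcOH, 30% H2O2, 0 °C → rt
Reagents that add atoms: hydrogen peroxide, OO; n-butyllithium, [Li]CCCC (lithium of 4 only); trimethyl borate, COB(OC)OC (boron and methoxyls of 5 only)
Why: Bromine–lithium exchange, borylation and oxidative aryl migration from boron to oxygen; one equivalent of n-BuLi should exchange only one bromine, because a second exchange would have to build a dianion. This breaks the symmetry without a statistical step.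

Step 4
Reactants: 6 3-(benzyloxy)-5-bromo-2,4-dimethoxyphenol
Product: 7 1,3-bis(benzyloxy)-5-bromo-2,4-dimethoxybenzene
Conditions: BnBr, K2CO3, DMF, rt
Reagents that add atoms: benzyl bromide, BrCc1ccccc1
Why: Williamson ether synthesis on a phenol with one free ortho position; this benzyl group protects the future C5 hydroxyl.

Step 5
Reactants: 7 1,3-bis(benzyloxy)-5-bromo-2,4-dimethoxybenzene
Product: 8 3,5-bis(benzyloxy)-2,4-dimethoxyphenol
Conditions: Pd2(dba)3, tBuXPhos, KOH, 1,4-dioxane/H2O, 100 °C, degassed; then 1 M HCl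
Reagents that add atoms: potassium hydroxide, [K+].[OH-]
Why: Palladium-catalysed hydroxylation of an aryl bromide with hydroxide (C–O cross-coupling with a bulky biarylphosphine); the substrate has a single halogen, one ortho substituent at the reacting carbon and no base-sensitive group.

Step 6
Reactants: 9 3,4-dihydroxyphenylacetic acid
Product: 10 benzyl 2-[3,4-bis(benzyloxy)phenyl]acetate
Conditions: BnBr (3.3 equiv), K2CO3, DMF, 60 °C, under argon
Reagents that add atoms: benzyl bromide, BrCc1ccccc1
Why: Williamson etherification of both phenols and alkylation of the carboxylate in one pot; exclusion of air protects the catechol dianion.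

Step 7
Reactants: 10 benzyl 2-[3,4-bis(benzyloxy)phenyl]acetate
Product: 12 benzyl 2-bromo-2-[3,4-bis(benzyloxy)phenyl]acetate (racemic), via silyl ketene acetal 11 (not isolated)
Conditions: LiN(SiMe3)2, Me3SiCl, THF, −78 °C; then NBS, −78 → 0 °C
Reagents that add atoms: N-bromosuccinimide, O=C1CCC(=O)N1Br; chlorotrimethylsilane, C[Si](C)(C)Cl (silyl group of 11 only)
Why: Enolate silylation followed by electrophilic bromination of the silyl ketene acetal; the ionic course is chosen because radical bromination would attack the benzyl ether methylenes. The new centre is racemic and is erased in step 11.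

Step 8
Reactants: 8 3,5-bis(benzyloxy)-2,4-dimethoxyphenol; 12 benzyl 2-bromo-2-[3,4-bis(benzyloxy)phenyl]acetate (racemic)
Product: 13 benzyl 2-[3,5-bis(benzyloxy)-2,4-dimethoxyphenoxy]-2-[3,4-bis(benzyloxy)phenyl]acetate (racemic)
Conditions: K2CO3, acetone, rt
Reagents that add atoms: none
Why: Williamson-type substitution of an activated benzylic α-bromo ester by a phenoxide; 8 has a single hydroxyl and the bromide has no β-hydrogen, so neither double alkylation nor elimination can occur.

Step 9
Reactants: 13 benzyl 2-[3,5-bis(benzyloxy)-2,4-dimethoxyphenoxy]-2-[3,4-bis(benzyloxy)phenyl]acetate (racemic)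
Product: 14 2-[3,5-bis(benzyloxy)-2,4-dimethoxyphenoxy]-2-[3,4-bis(benzyloxy)phenyl]acetic acid (racemic)
Conditions: LiOH, THF/H2O, rt; then 1 M HCl
Reagents that add atoms: lithium hydroxide, [Li+].[OH-]
Why: Ester saponification; benzyl aryl ethers are inert to aqueous hydroxide at room temperature.

Step 10
Reactants: 14 2-[3,5-bis(benzyloxy)-2,4-dimethoxyphenoxy]-2-[3,4-bis(benzyloxy)phenyl]acetic acid (racemic)
Product: 16 4,6-bis(benzyloxy)-2-[3,4-bis(benzyloxy)phenyl]-5,7-dimethoxy-1-benzofuran-3(2H)-one (racemic), via mixed trifluoroacetic anhydride 15 (not isolated)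
Conditions: (CF3CO)2O, CH2Cl2, 0 °C → rt, under argon; aq NaHCO3
Reagents that add atoms: trifluoroacetic anhydride, O=C(OC(=O)C(F)(F)F)C(F)(F)F (trifluoroacetyl group of 15 only)
Why: Intramolecular Friedel–Crafts acylation through the mixed anhydride; the only free ring A carbon has oxygen substituents at both ortho positions and at the para position, so it should react without a metal Lewis acid that would endanger the benzyl ethers. The product is used at once because it enolises and autoxidises easily.

Step 11
Reactants: 16 4,6-bis(benzyloxy)-2-[3,4-bis(benzyloxy)phenyl]-5,7-dimethoxy-1-benzofuran-3(2H)-one (racemic)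
Product: 17 {[4,6-bis(benzyloxy)-2-[3,4-bis(benzyloxy)phenyl]-5,7-dimethoxy-1-benzofuran-3-yl]oxy}(tert-butyl)dimethylsilane
Conditions: TBSOTf, Et3N, CH2Cl2, 0 °C
Reagents that add atoms: tert-butyldimethylsilyl trifluoromethanesulfonate, CC(C)(C)[Si](C)(C)OS(=O)(=O)C(F)(F)F
Why: Enol silylation of a ketone (soft enolisation); O-silylation is driven by formation of the aromatic benzofuran and removes the C2 stereocentre.

Step 12
Reactants: 17 {[4,6-bis(benzyloxy)-2-[3,4-bis(benzyloxy)phenyl]-5,7-dimethoxy-1-benzofuran-3-yl]oxy}(tert-butyl)dimethylsilane; 18 bromoform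
Product: 21 5,7-bis(benzyloxy)-2-[3,4-bis(benzyloxy)phenyl]-3-bromo-6,8-dimethoxy-4H-chromen-4-one, via dibromocyclopropane 19 (not isolated), via 4-siloxyflavylium bromide 20 (not isolated)
Conditions: KOtBu, toluene/hexane, −20 °C → rt, 18 added slowly; aq NH4Cl
Reagents that add atoms: none
Why: Proposed new method: α-elimination of HBr from 18 by KOtBu gives electrophilic dibromocarbene, which should add to the C2=C3 bond of 17, the only alkene and one with two oxygen donors, to form the cis-fused dibromocyclopropane 19; the closest known reaction types are the Ciamician–Dennstedt expansion of indoles to 3-haloquinolines and the dihalocarbene expansion of cyclic silyl enol ethers to 2-halo enones, neither shown on a 3-siloxybenzofuran. Disrotatory electrocyclic opening of 19 with loss of the bromide lying syn to O1 and C3a (the geometry the Woodward–Hoffmann–DePuy rule requires when the ring atoms turn inward) breaks the old C2–C3 bond and gives the aromatic 4-siloxyflavylium bromide 20, whose formation is the driving force. Bromide then takes the silyl group from O4, which leaves the C4 carbonyl, so the carbene carbon ends as C3 bearing bromine with new C2–C3 and C3–C4 bonds; the silyl bromide is hydrolysed to the silanol in the work-up. Ring C is therefore closed as a six-membered pyranone by one-carbon ring expansion of the furan ring (cyclopropanation, then two-electron electrocyclic opening), not by cyclisation of an open chain. The two stereocentres of 19 are cis by ring constraint, racemic and destroyed on opening, so the step sets no stereocentre. The selectivity needed is chemoselectivity for the enol ether over the arenes and the benzylic C–H bonds: ring A has no free position, ring B and the benzyl groups are far weaker π-nucleophiles than a doubly oxygenated alkene, and slow addition of 18 at low temperature keeps the carbene concentration low enough to disfavour C–H insertion. The hindered silyl group and a hydrocarbon medium in which KOtBu barely dissolves are chosen so that the Si–O bond outlasts the base until the cyclopropane has formed.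

Step 13
Reactants: 21 5,7-bis(benzyloxy)-2-[3,4-bis(benzyloxy)phenyl]-3-bromo-6,8-dimethoxy-4H-chromen-4-one
Product: 23 5,7-bis(benzyloxy)-2-[3,4-bis(benzyloxy)phenyl]-3-hydroxy-6,8-dimethoxy-4H-chromen-4-one, via pinacol boronate 22 (not isolated)
Conditions: B2pin2, PdCl2(dppf), KOAc, 1,4-dioxane, 85 °C; then 30% H2O2, pH 7 phosphate buffer, THF, 0 °C → rt
Reagents that add atoms: hydrogen peroxide, OO; bis(pinacolato)diboron, CC1(C)OB(OC1(C)C)B1OC(C)(C)C(C)(C)O1 (boron and pinacol of 22 only)
Why: Miyaura borylation of a vinylic bromide followed by oxidation of the C–B bond; the weak base KOAc and buffered peroxide avoid the nucleophilic attack at C2 that hydroxide or alkoxide would cause, and the boronate is oxidised in the same flask because an α-boryl enone is prone to protodeboronation.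

Step 14
Reactants: 23 5,7-bis(benzyloxy)-2-[3,4-bis(benzyloxy)phenyl]-3-hydroxy-6,8-dimethoxy-4H-chromen-4-one
Product: 24 2-(3,4-dihydroxyphenyl)-3,5,7-trihydroxy-6,8-dimethoxy-4H-chromen-4-one (3,5,7,3',4'-pentahydroxy-6,8-dimethoxyflavone)
Conditions: H2 (1 atm), 10% Pd/C, THF/MeOH, rt
Reagents that add atoms: none
Why: Hydrogenolysis of four benzyl aryl ethers under neutral conditions; the C2=C3 bond of a flavonol is part of a vinylogous ester and is normally not reduced, and the methyl ethers are untouched.

## Compound list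

1 | 2,6-dimethoxyphenol (syringol) | COc1cccc(OC)c1O | starting material
2 | 2-(benzyloxy)-1,3-dimethoxybenzene | COc1cccc(OC)c1OCc1ccccc1 | intermediate
3 | 3-(benzyloxy)-1,5-dibromo-2,4-dimethoxybenzene | COc1c(Br)cc(Br)c(OC)c1OCc1ccccc1 | intermediate
4 | [3-(benzyloxy)-5-bromo-2,4-dimethoxyphenyl]lithium | COc1c([Li])cc(Br)c(OC)c1OCc1ccccc1 | intermediate
5 | dimethyl [3-(benzyloxy)-5-bromo-2,4-dimethoxyphenyl]boronate | COc1c(B(OC)OC)cc(Br)c(OC)c1OCc1ccccc1 | intermediate
6 | 3-(benzyloxy)-5-bromo-2,4-dimethoxyphenol | COc1c(O)cc(Br)c(OC)c1OCc1ccccc1 | intermediate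
7 | 1,3-bis(benzyloxy)-5-bromo-2,4-dimethoxybenzene | COc1c(OCc2ccccc2)cc(Br)c(OC)c1OCc1ccccc1 | intermediate
8 | 3,5-bis(benzyloxy)-2,4-dimethoxyphenol | COc1c(OCc2ccccc2)cc(O)c(OC)c1OCc1ccccc1 | intermediate
9 | 3,4-dihydroxyphenylacetic acid | OC(=O)Cc1ccc(O)c(O)c1 | starting material
10 | benzyl 2-[3,4-bis(benzyloxy)phenyl]acetate | O=C(Cc1ccc(OCc2ccccc2)c(OCc2ccccc2)c1)OCc1ccccc1 | intermediate
11 | {[1-(benzyloxy)-2-[3,4-bis(benzyloxy)phenyl]ethenyl]oxy}trimethylsilane (double-bond geometry not defined) | C[Si](C)(C)OC(OCc1ccccc1)=Cc1ccc(OCc2ccccc2)c(OCc2ccccc2)c1 | intermediate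
12 | benzyl 2-bromo-2-[3,4-bis(benzyloxy)phenyl]acetate (racemic) | O=C(OCc1ccccc1)C(Br)c1ccc(OCc2ccccc2)c(OCc2ccccc2)c1 | intermediate
13 | benzyl 2-[3,5-bis(benzyloxy)-2,4-dimethoxyphenoxy]-2-[3,4-bis(benzyloxy)phenyl]acetate (racemic) | COc1c(OCc2ccccc2)cc(OC(C(=O)OCc2ccccc2)c2ccc(OCc3ccccc3)c(OCc3ccccc3)c2)c(OC)c1OCc1ccccc1 | intermediate
14 | 2-[3,5-bis(benzyloxy)-2,4-dimethoxyphenoxy]-2-[3,4-bis(benzyloxy)phenyl]acetic acid (racemic) | COc1c(OCc2ccccc2)cc(OC(C(=O)O)c2ccc(OCc3ccccc3)c(OCc3ccccc3)c2)c(OC)c1OCc1ccccc1 | intermediate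
15 | 2-[3,5-bis(benzyloxy)-2,4-dimethoxyphenoxy]-2-[3,4-bis(benzyloxy)phenyl]acetic trifluoroacetic anhydride (racemic) | COc1c(OCc2ccccc2)cc(OC(C(=O)OC(=O)C(F)(F)F)c2ccc(OCc3ccccc3)c(OCc3ccccc3)c2)c(OC)c1OCc1ccccc1 | intermediate
16 | 4,6-bis(benzyloxy)-2-[3,4-bis(benzyloxy)phenyl]-5,7-dimethoxy-1-benzofuran-3(2H)-one (racemic) | COc1c(OCc2ccccc2)c(OC)c2OC(c3ccc(OCc4ccccc4)c(OCc4ccccc4)c3)C(=O)c2c1OCc1ccccc1 | intermediate
17 | {[4,6-bis(benzyloxy)-2-[3,4-bis(benzyloxy)phenyl]-5,7-dimethoxy-1-benzofuran-3-yl]oxy}(tert-butyl)dimethylsilane | COc1c(OCc2ccccc2)c(OC)c2oc(-c3ccc(OCc4ccccc4)c(OCc4ccccc4)c3)c(O[Si](C)(C)C(C)(C)C)c2c1OCc1ccccc1 | intermediate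
18 | bromoform | BrC(Br)Br | starting material
19 | 4,6-bis(benzyloxy)-1a-[3,4-bis(benzyloxy)phenyl]-1,1-dibromo-6b-[(tert-butyldimethylsilyl)oxy]-3,5-dimethoxy-1a,6b-dihydro-1H-cyclopropa[b][1]benzofuran (racemic, cis-fused) | COc1c(OCc2ccccc2)c(OC)c2OC3(c4ccc(OCc5ccccc5)c(OCc5ccccc5)c4)C(Br)(Br)C3(O[Si](C)(C)C(C)(C)C)c2c1OCc1ccccc1 | intermediate
20 | 5,7-bis(benzyloxy)-2-[3,4-bis(benzyloxy)phenyl]-3-bromo-4-[(tert-butyldimethylsilyl)oxy]-6,8-dimethoxychromenylium bromide | COc1c(OCc2ccccc2)c(OC)c2[o+]c(-c3ccc(OCc4ccccc4)c(OCc4ccccc4)c3)c(Br)c(O[Si](C)(C)C(C)(C)C)c2c1OCc1ccccc1.[Br-] | intermediate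
21 | 5,7-bis(benzyloxy)-2-[3,4-bis(benzyloxy)phenyl]-3-bromo-6,8-dimethoxy-4H-chromen-4-one | COc1c(OCc2ccccc2)c(OC)c2oc(-c3ccc(OCc4ccccc4)c(OCc4ccccc4)c3)c(Br)c(=O)c2c1OCc1ccccc1 | intermediate
22 | 5,7-bis(benzyloxy)-2-[3,4-bis(benzyloxy)phenyl]-6,8-dimethoxy-3-(4,4,5,5-tetramethyl-1,3,2-dioxaborolan-2-yl)-4H-chromen-4-one | COc1c(OCc2ccccc2)c(OC)c2oc(-c3ccc(OCc4ccccc4)c(OCc4ccccc4)c3)c(B3OC(C)(C)C(C)(C)O3)c(=O)c2c1OCc1ccccc1 | intermediate
23 | 5,7-bis(benzyloxy)-2-[3,4-bis(benzyloxy)phenyl]-3-hydroxy-6,8-dimethoxy-4H-chromen-4-one | COc1c(OCc2ccccc2)c(OC)c2oc(-c3ccc(OCc4ccccc4)c(OCc4ccccc4)c3)c(O)c(=O)c2c1OCc1ccccc1 | intermediate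
24 | 2-(3,4-dihydroxyphenyl)-3,5,7-trihydroxy-6,8-dimethoxy-4H-chromen-4-one | COc1c(O)c(OC)c2oc(-c3ccc(O)c(O)c3)c(O)c(=O)c2c1O | target

## Step count and risks

Total: 14 steps. Longest linear sequence: 12 steps (steps 1 to 5 and 8 to 14, from 1); the ring B branch (steps 6 and 7) joins at step 8.

**Step 12 (key step, proposed new method).**
- Most likely failure: cleavage of the Si–O bond by tert-butoxide before the carbene arrives. The liberated enolate would then be alkylated by the carbene at C2 (abnormal Reimer–Tiemann course) without ring expansion.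
- Also possible: carbene insertion into benzylic C–H bonds, slow addition to the crowded tetrasubstituted double bond, or attack of excess alkoxide at C2 of the ring-expanded product.
- Fallback with known chemistry, setting out from 8 and coming back at 23: 8 is C-acetylated at its only free ring position (Ac2O, BF3·OEt2, 0 °C → rt) to 1-[2,4-bis(benzyloxy)-6-hydroxy-3,5-dimethoxyphenyl]ethan-1-one F1. Claisen–Schmidt condensation with commercial 3,4-bis(benzyloxy)benzaldehyde (KOH, EtOH) gives (E)-1-[2,4-bis(benzyloxy)-6-hydroxy-3,5-dimethoxyphenyl]-3-[3,4-bis(benzyloxy)phenyl]prop-2-en-1-one F2. Oxidative cyclisation (catalytic I2, DMSO, 120 °C) gives 5,7-bis(benzyloxy)-2-[3,4-bis(benzyloxy)phenyl]-6,8-dimethoxy-4H-chromen-4-one F3. Dimethyldioxirane epoxidises its C2=C3 bond to 4,6-bis(benzyloxy)-1a-[3,4-bis(benzyloxy)phenyl]-3,5-dimethoxy-1a,7a-dihydro-7H-oxireno[2,3-b]chromen-7-one F4, which opens under TsOH catalysis to 23.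

**Step 10.**
- Most likely failure: loss of carbon monoxide from the activated acyl species, because the cation left behind is stabilised by the aryloxy oxygen and by ring B. Acid-induced loss of benzyl groups and autoxidation of the enolisable product are further risks.
- Fallback, setting out from 8 and coming back at 16, closing the O1–C2 bond last: Houben–Hoesch acylation of 8 with commercial 2-[3,4-bis(benzyloxy)phenyl]acetonitrile (HCl, ZnCl2, Et2O, 0 °C) gives the salt 1-[2,4-bis(benzyloxy)-6-hydroxy-3,5-dimethoxyphenyl]-2-[3,4-bis(benzyloxy)phenyl]ethan-1-iminium chloride F5. Aqueous hydrolysis converts it into 1-[2,4-bis(benzyloxy)-6-hydroxy-3,5-dimethoxyphenyl]-2-[3,4-bis(benzyloxy)phenyl]ethan-1-one F6. Diazo transfer (4-acetamidobenzenesulfonyl azide, DBU, MeCN) gives 1-[2,4-bis(benzyloxy)-6-hydroxy-3,5-dimethoxyphenyl]-2-[3,4-bis(benzyloxy)phenyl]-2-diazoethan-1-one F7. Rh2(OAc)4-catalysed intramolecular O–H insertion then closes the furanone ring to 16.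

**Step 13.**
- Most likely failure: replacement of bromine or boron at C3 by hydrogen (hydrodehalogenation during slow transmetalation at the hindered carbon, or protodeboronation of the α-boryl enone).
- Fallback, setting out from 21 and coming back at 23, forming the C–O bond directly at palladium: coupling of 21 with (E)-benzaldehyde oxime as a hydroxide surrogate (Pd2(dba)3, tBuBrettPhos, Cs2CO3, DMF, 80 °C) gives (E)-benzaldehyde O-{5,7-bis(benzyloxy)-2-[3,4-bis(benzyloxy)phenyl]-6,8-dimethoxy-4-oxo-4H-chromen-3-yl}oxime F8. Under the basic conditions it fragments to 23 and benzonitrile.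

**Step 7.**
- Most likely failure: self-alkylation (the enolate or ketene acetal attacks bromo ester already formed), and ionisation of the electron-rich benzylic bromide during isolation.
- Fallback, setting out from 10 and coming back at 13, avoiding the bromide: diazo transfer to 10 (4-acetamidobenzenesulfonyl azide, DBU, MeCN) gives benzyl 2-[3,4-bis(benzyloxy)phenyl]-2-diazoacetate F9. Rh2(OAc)4-catalysed O–H insertion of its carbenoid into phenol 8 gives 13 directly.

## Further compounds

F1 | step 12 | 1-[2,4-bis(benzyloxy)-6-hydroxy-3,5-dimethoxyphenyl]ethan-1-one | COc1c(OCc2ccccc2)c(C(C)=O)c(O)c(OC)c1OCc1ccccc1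
F2 | step 12 | (E)-1-[2,4-bis(benzyloxy)-6-hydroxy-3,5-dimethoxyphenyl]-3-[3,4-bis(benzyloxy)phenyl]prop-2-en-1-one | COc1c(OCc2ccccc2)c(C(=O)/C=C/c2ccc(OCc3ccccc3)c(OCc3ccccc3)c2)c(O)c(OC)c1OCc1ccccc1
F3 | step 12 | 5,7-bis(benzyloxy)-2-[3,4-bis(benzyloxy)phenyl]-6,8-dimethoxy-4H-chromen-4-one | COc1c(OCc2ccccc2)c(OC)c2oc(-c3ccc(OCc4ccccc4)c(OCc4ccccc4)c3)cc(=O)c2c1OCc1ccccc1
F4 | step 12 | 4,6-bis(benzyloxy)-1a-[3,4-bis(benzyloxy)phenyl]-3,5-dimethoxy-1a,7a-dihydro-7H-oxireno[2,3-b]chromen-7-one (racemic) | COc1c(OCc2ccccc2)c(OC)c2OC3(c4ccc(OCc5ccccc5)c(OCc5ccccc5)c4)OC3C(=O)c2c1OCc1ccccc1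
F5 | step 10 | 1-[2,4-bis(benzyloxy)-6-hydroxy-3,5-dimethoxyphenyl]-2-[3,4-bis(benzyloxy)phenyl]ethan-1-iminium chloride | COc1c(OCc2ccccc2)c(C(=[NH2+])Cc2ccc(OCc3ccccc3)c(OCc3ccccc3)c2)c(O)c(OC)c1OCc1ccccc1.[Cl-]
F6 | step 10 | 1-[2,4-bis(benzyloxy)-6-hydroxy-3,5-dimethoxyphenyl]-2-[3,4-bis(benzyloxy)phenyl]ethan-1-one | COc1c(OCc2ccccc2)c(C(=O)Cc2ccc(OCc3ccccc3)c(OCc3ccccc3)c2)c(O)c(OC)c1OCc1ccccc1
F7 | step 10 | 1-[2,4-bis(benzyloxy)-6-hydroxy-3,5-dimethoxyphenyl]-2-[3,4-bis(benzyloxy)phenyl]-2-diazoethan-1-one | COc1c(OCc2ccccc2)c(C(=O)C(=[N+]=[N-])c2ccc(OCc3ccccc3)c(OCc3ccccc3)c2)c(O)c(OC)c1OCc1ccccc1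
F8 | step 13 | (E)-benzaldehyde O-{5,7-bis(benzyloxy)-2-[3,4-bis(benzyloxy)phenyl]-6,8-dimethoxy-4-oxo-4H-chromen-3-yl}oxime | COc1c(OCc2ccccc2)c(OC)c2oc(-c3ccc(OCc4ccccc4)c(OCc4ccccc4)c3)c(O/N=C/c3ccccc3)c(=O)c2c1OCc1ccccc1
F9 | step 7 | benzyl 2-[3,4-bis(benzyloxy)phenyl]-2-diazoacetate | [N-]=[N+]=C(C(=O)OCc1ccccc1)c1ccc(OCc2ccccc2)c(OCc2ccccc2)c1
A1 | alternative 1 | 3-[3,4-bis(benzyloxy)phenyl]-1-[2,4,6-tris(benzyloxy)-3,5-dimethoxyphenyl]prop-2-yn-1-one | COc1c(OCc2ccccc2)c(OC)c(OCc2ccccc2)c(C(=O)C#Cc2ccc(OCc3ccccc3)c(OCc3ccccc3)c2)c1OCc1ccccc1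
A2 | alternative 1 | 1,3,5-tris(benzyloxy)-2-iodo-4,6-dimethoxybenzene | COc1c(OCc2ccccc2)c(OC)c(OCc2ccccc2)c(I)c1OCc1ccccc1
A3 | alternative 1 | 1,2-bis(benzyloxy)-4-ethynylbenzene | C#Cc1ccc(OCc2ccccc2)c(OCc2ccccc2)c1
A4 | alternative 1 | carbon monoxide | [C-]#[O+]
A5 | alternative 2 | 3,5,7-tris(benzyloxy)-2-[3,4-bis(benzyloxy)phenyl]-6,8-dimethoxy-4H-chromen-4-one | COc1c(OCc2ccccc2)c(OC)c2oc(-c3ccc(OCc4ccccc4)c(OCc4ccccc4)c3)c(OCc3ccccc3)c(=O)c2c1OCc1ccccc1
A6 | alternative 2 | 3,5,7-tris(benzyloxy)-2-[3,4-bis(benzyloxy)phenyl]-6,8-dibromo-4H-chromen-4-one | Brc1c(OCc2ccccc2)c(Br)c2oc(-c3ccc(OCc4ccccc4)c(OCc4ccccc4)c3)c(OCc3ccccc3)c(=O)c2c1OCc1ccccc1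
A7 | alternative 2 | quercetin, 2-(3,4-dihydroxyphenyl)-3,5,7-trihydroxy-4H-chromen-4-one | O=c1c(O)c(-c2ccc(O)c(O)c2)oc2cc(O)cc(O)c12
A8 | alternative 2 | sodium methoxide | [Na+].[O-]C
A9 | alternative 3 | 3,7-bis(benzyloxy)-2-[3,4-bis(benzyloxy)phenyl]-5,8-dihydroxy-6-methoxy-4H-chromen-4-one | COc1c(OCc2ccccc2)c(O)c2oc(-c3ccc(OCc4ccccc4)c(OCc4ccccc4)c3)c(OCc3ccccc3)c(=O)c2c1O
A10 | alternative 3 | 2-(benzyloxy)-4-[5-(benzyloxy)-6-[3,4-bis(benzyloxy)phenyl]-4-oxo-4H-pyran-3-yl]-4-hydroxy-3-methoxycyclobut-2-en-1-one (racemic) | COC1=C(OCc2ccccc2)C(=O)C1(O)c1coc(-c2ccc(OCc3ccccc3)c(OCc3ccccc3)c2)c(OCc2ccccc2)c1=O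
A11 | alternative 3 | 3-(benzyloxy)-4-methoxycyclobut-3-ene-1,2-dione | COC1=C(OCc2ccccc2)C(=O)C1=O
A12 | alternative 3 | 3-(benzyloxy)-2-[3,4-bis(benzyloxy)phenyl]-4H-pyran-4-one | O=c1ccoc(-c2ccc(OCc3ccccc3)c(OCc3ccccc3)c2)c1OCc1ccccc1
A13 | alternative 3 | (3Z)-2-(benzyloxy)-4-[5-(benzyloxy)-6-[3,4-bis(benzyloxy)phenyl]-4-oxo-4H-pyran-3-yl]-4-hydroxy-3-methoxybuta-1,3-dien-1-one | O=C=C(OCc1ccccc1)/C(OC)=C(/O)c1coc(-c2ccc(OCc3ccccc3)c(OCc3ccccc3)c2)c(OCc2ccccc2)c1=O
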